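**Strategy.** In the target, C3 and the benzylic carbon on C4 stand 1,3 to each other across the stereocentre C4, so both can be folded back into a cyclopropane. The key step therefore makes the vanillyl aryl–CH2 bond and the exocyclic C3=CH bond in one flask. Its precursor is the small bicyclic lactone diethyl [(1R,5S)-2-oxo-3-oxabicyclo[3.1.0]hexan-1-yl]phosphonate, made from (R)-epichlorohydrin, which already holds C4 in the right configuration. An arylcopper reagent opens the cyclopropane at its CH2, and the phosphonate carbanion so released olefinates protected syringaldehyde to the E-benzylidene lactone. Two silylations, one Grignard formation and a final desilylation are the only other steps.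

Key step: step 5

Assumption (chemistry): the anion of triethyl phosphonoacetate is taken to react with (R)-epichlorohydrin in the same order of events as malonate anions do (epoxide CH2 first, chloride second); this fixes the absolute configuration used below.

Step 1
Reactants: 1 (R)-epichlorohydrin; 2 triethyl phosphonoacetate
Product: 3 diethyl [(1R,5S)-2-oxo-3-oxabicyclo[3.1.0]hexan-1-yl]phosphonate
Conditions: NaOEt (1.1 equiv), EtOH, 0 °C → reflux
Reagents that add atoms: none
Why: Double alkylation of an active-methylene compound with epichlorohydrin, as practised with malonates: the anion opens the epoxide at CH2, the alkoxide displaces chloride to a new epoxide, and the re-formed carbanion opens it 3-exo-tet with inversion, which sets C5 (and C1 through the obligatory cis fusion), the bulkier phosphoryl group being expected trans to the CH2O arm so that the ester is the group that lactonises.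

Step 2
Reactants: 4 4-bromo-2-methoxyphenol
Product: 5 (4-bromo-2-methoxyphenoxy)(tert-butyl)dimethylsilane
Conditions: TBSCl, imidazole, DMF, rt
Reagents that add atoms: tert-butyldimethylsilyl chloride, CC(C)(C)[Si](C)(C)Cl
Why: Standard silylation of a phenol, giving an aryl silyl ether that tolerates Grignard formation and organocopper chemistry.

Step 3
Reactants: 5 (4-bromo-2-methoxyphenoxy)(tert-butyl)dimethylsilane
Product: 6 {4-[(tert-butyldimethylsilyl)oxy]-3-methoxyphenyl}magnesium bromide (titrated THF solution, used directly)
Conditions: Mg turnings, I2 (cat.), THF, 40 °C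
Reagents that add atoms: magnesium, [Mg]
Why: Grignard formation by insertion of magnesium into the aryl C–Br bond, to which the silyl and methyl ethers are inert.

Step 4
Reactants: 7 syringaldehyde
Product: 8 4-[(tert-butyldimethylsilyl)oxy]-3,5-dimethoxybenzaldehyde
Conditions: TBSCl, imidazole, DMAP (cat.), DMF, rt → 40 °C
Reagents that add atoms: tert-butyldimethylsilyl chloride, CC(C)(C)[Si](C)(C)Cl
Why: Silylation of the hindered phenol removes the acidic OH, which would otherwise quench the enolate of step 5 and deactivate the aldehyde as its phenoxide.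

Step 5
Reactants: 3 diethyl [(1R,5S)-2-oxo-3-oxabicyclo[3.1.0]hexan-1-yl]phosphonate; 6 {4-[(tert-butyldimethylsilyl)oxy]-3-methoxyphenyl}magnesium bromide; 8 4-[(tert-butyldimethylsilyl)oxy]-3,5-dimethoxybenzaldehyde
Product: 10 (3E,4R)-3-{4-[(tert-butyldimethylsilyl)oxy]-3,5-dimethoxybenzylidene}-4-{4-[(tert-butyldimethylsilyl)oxy]-3-methoxybenzyl}oxolan-2-one, via bromomagnesium phosphonoenolate 9 (not isolated)
Conditions: 6 (1.1 equiv), CuI (15 mol %), THF, −40 → 0 °C; then 8 (1.3 equiv), 0 → 50 °C; aq NH4Cl
Reagents that add atoms: none
Why: An arylcopper(I) species from 6 and CuI attacks the cyclopropane CH2 (C6 of 3) in an SN2-type homoconjugate addition and cleaves the C1–C6 bond, which lies almost perpendicular to the lactone plane and overlaps with the lactone C=O π* while the Mg-chelated P=O stabilises the developing carbanion; the resulting enolate 9 adds to aldehyde 8 and collapses through an oxaphosphetane to the alkene with loss of diethyl phosphate (Horner–Wadsworth–Emmons olefination). The closest known reaction types are the copper-catalysed Grignard opening of the ester-activated congener of 3 at the same CH2 and the HWE olefination of α-phosphono-γ-butyrolactones with aryl aldehydes. No ring is closed: the lactone is carried through and the three-membered ring is opened, so no mode of closure has to be met. The C4 stereocentre of 10 is not made here; it is C5 of 3, which takes no part in the bond cleavage and is not acidic afterwards, so it is carried over unchanged (the descriptor changes from S to R only because phosphorus leaves the neighbouring carbon). The new stereo-element is the E double bond, which should follow from reversible Mg-mediated addition and elimination through the less crowded oxaphosphetane with the aryl group anti to the lactone carbonyl, which is also the thermodynamically preferred isomer. The step needs attack at C6 and not at C5, the lactone C=O or phosphorus, which the unhindered primary carbon, copper catalysis at low temperature and the near-stoichiometric charge of 6 (so that little is left to add to 8) should secure.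

Step 6
Reactants: 10 (3E,4R)-3-{4-[(tert-butyldimethylsilyl)oxy]-3,5-dimethoxybenzylidene}-4-{4-[(tert-butyldimethylsilyl)oxy]-3-methoxybenzyl}oxolan-2-one
Product: 11 (3E,4R)-3-(4-hydroxy-3,5-dimethoxybenzylidene)-4-(4-hydroxy-3-methoxybenzyl)oxolan-2-one (CNP0351244.1)
Conditions: TBAF (2.4 equiv), AcOH (2.6 equiv), THF, 0 °C → rt
Reagents that add atoms: none
Why: Fluoride-induced cleavage of both aryl silyl ethers, buffered with acetic acid so that the phenoxides are protonated at once and the lactone, the E-alkene and C4 stay untouched.

**Compound list**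

1 | (R)-epichlorohydrin, (2R)-2-(chloromethyl)oxirane | ClC[C@H]1CO1 | starting material
2 | triethyl phosphonoacetate | CCOC(=O)CP(=O)(OCC)OCC | starting material
3 | diethyl [(1R,5S)-2-oxo-3-oxabicyclo[3.1.0]hexan-1-yl]phosphonate | C1[C@H]2COC(=O)[C@@]12P(=O)(OCC)OCC | intermediate
4 | 4-bromo-2-methoxyphenol | COc1cc(Br)ccc1O | starting material
5 | (4-bromo-2-methoxyphenoxy)(tert-butyl)dimethylsilane | COc1cc(Br)ccc1O[Si](C)(C)C(C)(C)C | intermediate
6 | {4-[(tert-butyldimethylsilyl)oxy]-3-methoxyphenyl}magnesium bromide | COc1cc([Mg]Br)ccc1O[Si](C)(C)C(C)(C)C | intermediate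
7 | syringaldehyde (4-hydroxy-3,5-dimethoxybenzaldehyde) | COc1cc(C=O)cc(OC)c1O | starting material
8 | 4-[(tert-butyldimethylsilyl)oxy]-3,5-dimethoxybenzaldehyde | COc1cc(C=O)cc(OC)c1O[Si](C)(C)C(C)(C)C | intermediate
9 | bromomagnesium enolate of diethyl {(4S)-4-[4-(tert-butyldimethylsilyloxy)-3-methoxybenzyl]-2-oxooxolan-3-yl}phosphonate (same spatial arrangement at C4 as in 10) | COc1cc(C[C@H]2COC(O[Mg]Br)=C2P(=O)(OCC)OCC)ccc1O[Si](C)(C)C(C)(C)C | intermediate (not isolated)
10 | (3E,4R)-3-{4-[(tert-butyldimethylsilyl)oxy]-3,5-dimethoxybenzylidene}-4-{4-[(tert-butyldimethylsilyl)oxy]-3-methoxybenzyl}oxolan-2-one | COc1cc(C[C@H]2COC(=O)/C2=C/c2cc(OC)c(O[Si](C)(C)C(C)(C)C)c(OC)c2)ccc1O[Si](C)(C)C(C)(C)C | intermediate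
11 | (3E,4R)-3-(4-hydroxy-3,5-dimethoxybenzylidene)-4-(4-hydroxy-3-methoxybenzyl)oxolan-2-one | COc1cc(C[C@H]2COC(=O)/C2=C/c2cc(OC)c(O)c(OC)c2)ccc1O | target

**Total step count:** 6

**Longest linear sequence:** 4 steps (4 → 5 → 6 → 10 → 11; steps 2, 3, 5 and 6)

**Steps most likely to fail**

Step 5. The arylcopper reagent may add to the lactone carbonyl or to phosphorus instead of opening the ring, because a phosphoryl group activates the cyclopropane less than an ester does. The magnesium phosphonoenolate may also olefinate slowly or with loss of E/Z control. The fallback sets out from 1. With di-tert-butyl malonate (t-BuOK, t-BuOH, reflux), 1 should give the ester-activated bicycle tert-butyl (1R,5R)-2-oxo-3-oxabicyclo[3.1.0]hexane-1-carboxylate F1. Copper-catalysed opening with 6 (CuI, THF, −30 °C), the transformation established for this ester class, should give tert-butyl (4R)-4-{4-[(tert-butyldimethylsilyl)oxy]-3-methoxybenzyl}-2-oxooxolane-3-carboxylate F2. TFA in CH2Cl2 at 0 °C followed by warming in toluene should remove isobutene and CO2 and leave (4R)-4-{4-[(tert-butyldimethylsilyl)oxy]-3-methoxybenzyl}oxolan-2-one F3. Its lithium enolate (LiHMDS, THF, −78 °C) should add to 8 to give the aldol (4R)-3-{[4-(tert-butyldimethylsilyloxy)-3,5-dimethoxyphenyl](hydroxy)methyl}-4-{4-[(tert-butyldimethylsilyl)oxy]-3-methoxybenzyl}oxolan-2-one F4 as a mixture of diastereomers. Dehydration by way of the mesylate (MsCl, Et3N, then DBU; E1cB, thermodynamic E) brings the sequence back to the route at 10.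

Step 1. First attack at the CH2Cl carbon instead of the epoxide would erode the enantiomeric purity. Ring closure with phosphorus cis to the CH2O arm would lead to O→P cyclisation instead of lactonisation. The fallback sets out from 2. Transesterification with allyl alcohol (DMAP cat., toluene, reflux, ethanol distilled off) should give prop-2-en-1-yl (diethoxyphosphoryl)acetate F5. Diazo transfer (p-acetamidobenzenesulfonyl azide, DBU, MeCN) should give prop-2-en-1-yl diazo(diethoxyphosphoryl)acetate F6. Enantioselective intramolecular cyclopropanation of the allyl group, with a chiral Co(II)–porphyrin metalloradical catalyst of the kind that accepts allyl diazoacetates bearing a second acceptor, closes the lactone-fused cyclopropane directly, so no lactone/phosphorus ambiguity can arise. The sequence comes back to the route at 3.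

Step 3. Magnesium insertion into the electron-rich aryl bromide may be slow or incomplete, and Wurtz-type homocoupling would upset the stoichiometry on which step 5 depends. The fallback sets out from 5. Bromine–lithium exchange (n-BuLi, THF, −78 °C) should give {4-[(tert-butyldimethylsilyl)oxy]-3-methoxyphenyl}lithium F7, which is transmetalated with MgBr2·OEt2. The sequence comes back to the route at 6.

**Further compounds**

F1 | step 5 | tert-butyl (1R,5R)-2-oxo-3-oxabicyclo[3.1.0]hexane-1-carboxylate | C1[C@H]2COC(=O)[C@@]12C(=O)OC(C)(C)C
F2 | step 5 | tert-butyl (4R)-4-{4-[(tert-butyldimethylsilyl)oxy]-3-methoxybenzyl}-2-oxooxolane-3-carboxylate (C3 epimers) | COc1cc(C[C@H]2COC(=O)C2C(=O)OC(C)(C)C)ccc1O[Si](C)(C)C(C)(C)C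
F3 | step 5 | (4R)-4-{4-[(tert-butyldimethylsilyl)oxy]-3-methoxybenzyl}oxolan-2-one | COc1cc(C[C@H]2COC(=O)C2)ccc1O[Si](C)(C)C(C)(C)C
F4 | step 5 | (4R)-3-{[4-(tert-butyldimethylsilyloxy)-3,5-dimethoxyphenyl](hydroxy)methyl}-4-{4-[(tert-butyldimethylsilyl)oxy]-3-methoxybenzyl}oxolan-2-one (mixture at C3 and at the carbinol carbon) | COc1cc(C[C@H]2COC(=O)C2C(O)c2cc(OC)c(O[Si](C)(C)C(C)(C)C)c(OC)c2)ccc1O[Si](C)(C)C(C)(C)C
F5 | step 1 | prop-2-en-1-yl (diethoxyphosphoryl)acetate | C=CCOC(=O)CP(=O)(OCC)OCC
F6 | step 1 | prop-2-en-1-yl diazo(diethoxyphosphoryl)acetate | C=CCOC(=O)C(=[N+]=[N-])P(=O)(OCC)OCC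
F7 | step 3 | {4-[(tert-butyldimethylsilyl)oxy]-3-methoxyphenyl}lithium | COc1cc([Li])ccc1O[Si](C)(C)C(C)(C)C
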